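## Retrosynthetic overview

1. The side-chain carbinol is cut at C1′–C2′: chelation-controlled addition of non-8-enylmagnesium bromide to the C5 aldehyde 15, so the terminal alkene enters last.
2. The C3 tetradecanoate comes from acylation of a cis-3-ol, the 3-ol from a 3-ketone, and the ketone from ozonolysis of an exocyclic methylene. C3 is thus carried through ring formation at the ketone oxidation level, as an sp2 carbon with one extra carbon that is later excised.
3. Key disconnection: the oxolane (the only ring, formed in step 4) is cut at C2–C3 and O1–C5, giving hexanal and the acyclic iodoalkenyl mesylate 5. Forward, an asymmetric nickel/chromium alkenylation joins C3 to C2 and the new C2 alkoxide closes onto C5 in the same flask.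
4. Enabling feature: in the oxolane, O1 and C2 are the carbonyl group of an aldehyde. The oxygen-bearing C3 next to C2 can serve as a metalated alkenyl carbon (polarity reversal of a carbonyl-level carbon), and C5 lies 1,4 to the C2 oxygen, so one alkoxide serves both bond formations.
5. Compound 5 comes in three steps from (S)-benzyl glycidyl ether, whose stereocentre becomes C5 with inversion.

Key step: step 4

Remark: oxolane numbering of the target is used (O1, C2 pentyl, C3 ester, C4, C5 side chain, C1′ carbinol); (S)-benzyl glycidyl ether, hexanal, tetradecanoyl chloride and 9-bromonon-1-ene are taken as commercial; coupling and ring closure of step 4 run in one flask and count as one step.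

## Route

Step 1
Reactants: 1 (2S)-2-[(benzyloxy)methyl]oxirane ((S)-benzyl glycidyl ether)
Product: 2 (2S)-1-(benzyloxy)pent-4-yn-2-ol
Conditions: LiC≡CH·H2NCH2CH2NH2, DMSO, 0 °C to rt; then H2O
Reagents that add atoms: lithium acetylide ethylenediamine complex, [Li+].[C-]#C.NCCN
Why: Epoxide ring opening (SN2) by the acetylide at the unsubstituted carbon; the stereocentre is untouched and becomes C5 of the target.

Step 2
Reactants: 2 (2S)-1-(benzyloxy)pent-4-yn-2-ol
Product: 3 (2S)-1-(benzyloxy)pent-4-yn-2-yl methanesulfonate
Conditions: MsCl, Et3N, CH2Cl2, 0 °C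
Reagents that add atoms: methanesulfonyl chloride, CS(=O)(=O)Cl
Why: O-Sulfonylation (mesylation) of the secondary alcohol with retention, which turns the future C5 oxygen into the leaving group for the ring closure.

Step 3
Reactants: 3 (2S)-1-(benzyloxy)pent-4-yn-2-yl methanesulfonate
Product: 5 (2S)-1-(benzyloxy)-4-iodopent-4-en-2-yl methanesulfonate, via iodoalkenylborane 4 (not isolated)
Conditions: B-iodo-9-borabicyclo[3.3.1]nonane, pentane, −20 °C; then AcOH, 0 °C
Reagents that add atoms: B-iodo-9-borabicyclo[3.3.1]nonane, IB1C2CCCC1CCC2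
Why: Haloboration–protodeboronation: syn iodoboration of the terminal alkyne puts boron on the terminal and iodine on the internal carbon, and acetic acid cleaves the C–B bond, a Markovnikov hydroiodination that should leave mesylate and benzyl ether untouched at low temperature.

Step 4
Reactants: 5 (2S)-1-(benzyloxy)-4-iodopent-4-en-2-yl methanesulfonate, 6 hexanal
Product: 8 (2S,5R)-5-[(benzyloxy)methyl]-3-methylidene-2-pentyloxolane, via hydroxy mesylate 7 (not isolated)
Conditions: CrCl2 (cat.), chiral ligand N-[2-(4-isopropyl-4,5-dihydro-1,3-oxazol-2-yl)-6-methylphenyl]methanesulfonamide (cat., antipode that directs addition to the Re face of the aldehyde), 1,8-bis(dimethylamino)naphthalene (cat.), NiCl2(2,9-dimethyl-1,10-phenanthroline) (cat.), Mn, Cp2ZrCl2, LiCl, MeCN, rt; then MeOH, K2CO3, 50 °C, same flask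
Reagents that add atoms: none
Why: Oxidative addition of the alkenyl iodide to zerovalent nickel and transmetalation to trivalent chromium give an alkenylchromium species that, held by the chiral oxazoline sulfonamide ligand, adds to the Re face of hexanal and forms the C2–C3 bond with the (S) carbinol centre; Cp2ZrCl2 takes the alkoxide off chromium and Mn returns chromium to the divalent state, so that chromium and nickel turn over. Methanol and K2CO3 then free the alkoxide, which displaces the secondary mesylate four atoms away and forms the O1–C5 bond. The closest known reaction type is the Nozaki–Hiyama–Kishi alkenylation of an aldehyde with a 2-iodoalk-1-ene followed by intramolecular Williamson etherification, an established way to 2,5-disubstituted 3-methylideneoxolanes. The oxolane closes in the 5-exo-tet mode. C2 is controlled by the ligand on chromium and C5 by clean SN2 inversion of the glycidol-derived (S) mesylate, which together should give the 2,5-trans ring. The step needs chemoselectivity for the aldehyde over the sulfonate, which the low basicity and nucleophilicity of organochromium reagents secure, and O-alkylation over elimination, which the favourable five-membered transition state secures.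

Step 5
Reactants: 8 (2S,5R)-5-[(benzyloxy)methyl]-3-methylidene-2-pentyloxolane
Product: 10 (2S,5R)-5-[(benzyloxy)methyl]-2-pentyloxolan-3-one, via spiro ozonide 9 (not isolated)
Conditions: O3, CH2Cl2, −78 °C; then PPh3, −78 °C to rt
Reagents that add atoms: ozone, [O-][O+]=O
Why: Ozonolysis with reductive work-up cleaves the only C=C bond of 8 and removes the extra carbon, unveiling the C3 ketone; neutral conditions should keep the enolisable C2 centre intact.

Step 6
Reactants: 10 (2S,5R)-5-[(benzyloxy)methyl]-2-pentyloxolan-3-one
Product: 11 (2S,3S,5R)-5-[(benzyloxy)methyl]-2-pentyloxolan-3-ol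
Conditions: LiBH(s-Bu)3, THF, −78 °C; then H2O
Reagents that add atoms: none
Why: Diastereoselective ketone reduction with a bulky hydride, which should attack anti to the adjacent C2 pentyl group and set the new C3 centre (S), cis to pentyl.

Step 7
Reactants: 11 (2S,3S,5R)-5-[(benzyloxy)methyl]-2-pentyloxolan-3-ol, 12 tetradecanoyl chloride
Product: 13 (2S,3S,5R)-5-[(benzyloxy)methyl]-2-pentyloxolan-3-yl tetradecanoate
Conditions: pyridine, DMAP (cat.), CH2Cl2, 0 °C to rt
Reagents that add atoms: none
Why: Acylation (DMAP-catalysed esterification) of the secondary alcohol with retention; no other hydroxyl group is free.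

Step 8
Reactants: 13 (2S,3S,5R)-5-[(benzyloxy)methyl]-2-pentyloxolan-3-yl tetradecanoate
Product: 14 (2S,3S,5R)-5-(hydroxymethyl)-2-pentyloxolan-3-yl tetradecanoate
Conditions: H2 (1 atm), 10% Pd/C, EtOAc, rt
Reagents that add atoms: none
Why: Hydrogenolysis of the benzyl ether; the molecule holds no alkene at this stage and the ester is inert.

Step 9
Reactants: 14 (2S,3S,5R)-5-(hydroxymethyl)-2-pentyloxolan-3-yl tetradecanoate
Product: 15 (2S,3S,5R)-5-formyl-2-pentyloxolan-3-yl tetradecanoate
Conditions: Dess–Martin periodinane, CH2Cl2, 0 °C to rt; used crude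
Reagents that add atoms: none
Why: Dess–Martin oxidation of the primary alcohol under neutral conditions, chosen to avoid epimerisation of the α-alkoxy aldehyde at C5 and acyl migration.

Step 10
Reactants: 16 9-bromonon-1-ene
Product: 17 (non-8-en-1-yl)magnesium bromide (Et2O solution, used directly)
Conditions: Mg, I2 (cat.), Et2O, reflux
Reagents that add atoms: magnesium, [Mg]
Why: Grignard reagent formation by insertion of Mg into the primary C–Br bond; the remote terminal alkene is inert.

Step 11
Reactants: 15 (2S,3S,5R)-5-formyl-2-pentyloxolan-3-yl tetradecanoate, 17 (non-8-en-1-yl)magnesium bromide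
Product: 18 (2S,3S,5R)-5-[(1R)-1-hydroxydec-9-en-1-yl]-2-pentyloxolan-3-yl tetradecanoate
Conditions: MgBr2·OEt2, CH2Cl2, −78 °C; then 17 (Et2O), −78 °C; then H2O
Reagents that add atoms: none
Why: Chelation-controlled Grignard addition: Mg ties the aldehyde oxygen to the ring oxygen O1, the nucleophile attacks the face away from C4 and should set C1′ (R), threo to C5, while the aldehyde reacts far faster than the ester at −78 °C.

## Compound list

1 | (2S)-2-[(benzyloxy)methyl]oxirane | c1ccccc1COC[C@@H]1CO1 | starting material
2 | (2S)-1-(benzyloxy)pent-4-yn-2-ol | c1ccccc1COC[C@@H](O)CC#C | intermediate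
3 | (2S)-1-(benzyloxy)pent-4-yn-2-yl methanesulfonate | c1ccccc1COC[C@@H](OS(C)(=O)=O)CC#C | intermediate
4 | 9-[(1Z,4S)-5-(benzyloxy)-2-iodo-4-(methanesulfonyloxy)pent-1-en-1-yl]-9-borabicyclo[3.3.1]nonane (formed in the flask) | c1ccccc1COC[C@@H](OS(C)(=O)=O)C/C(I)=C/B1C2CCCC1CCC2 | intermediate
5 | (2S)-1-(benzyloxy)-4-iodopent-4-en-2-yl methanesulfonate | c1ccccc1COC[C@@H](OS(C)(=O)=O)CC(I)=C | intermediate
6 | hexanal | CCCCCC=O | starting material
7 | (2S,5S)-1-(benzyloxy)-5-hydroxy-4-methylidenedecan-2-yl methanesulfonate (formed as its zirconium alkoxide, set free by methanol in the flask) | c1ccccc1COC[C@@H](OS(C)(=O)=O)CC(=C)[C@@H](O)CCCCC | intermediate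
8 | (2S,5R)-5-[(benzyloxy)methyl]-3-methylidene-2-pentyloxolane | c1ccccc1COC[C@H]1CC(=C)[C@H](CCCCC)O1 | intermediate
9 | (6S,8R)-8-[(benzyloxy)methyl]-6-pentyl-1,2,4,7-tetraoxaspiro[4.4]nonane (spiro ozonide, epimers at the spiro carbon, formed in the flask) | c1ccccc1COC[C@H]1CC2(OOCO2)[C@H](CCCCC)O1 | intermediate
10 | (2S,5R)-5-[(benzyloxy)methyl]-2-pentyloxolan-3-one | c1ccccc1COC[C@H]1CC(=O)[C@H](CCCCC)O1 | intermediate
11 | (2S,3S,5R)-5-[(benzyloxy)methyl]-2-pentyloxolan-3-ol | c1ccccc1COC[C@H]1C[C@H](O)[C@H](CCCCC)O1 | intermediate
12 | tetradecanoyl chloride | CCCCCCCCCCCCCC(=O)Cl | starting material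
13 | (2S,3S,5R)-5-[(benzyloxy)methyl]-2-pentyloxolan-3-yl tetradecanoate | c1ccccc1COC[C@H]1C[C@H](OC(=O)CCCCCCCCCCCCC)[C@H](CCCCC)O1 | intermediate
14 | (2S,3S,5R)-5-(hydroxymethyl)-2-pentyloxolan-3-yl tetradecanoate | OC[C@H]1C[C@H](OC(=O)CCCCCCCCCCCCC)[C@H](CCCCC)O1 | intermediate
15 | (2S,3S,5R)-5-formyl-2-pentyloxolan-3-yl tetradecanoate | O=C[C@H]1C[C@H](OC(=O)CCCCCCCCCCCCC)[C@H](CCCCC)O1 | intermediate
16 | 9-bromonon-1-ene | C=CCCCCCCCBr | starting material
17 | (non-8-en-1-yl)magnesium bromide | C=CCCCCCCC[Mg]Br | intermediate
18 | (2S,3S,5R)-5-[(1R)-1-hydroxydec-9-en-1-yl]-2-pentyloxolan-3-yl tetradecanoate | C=CCCCCCCC[C@@H](O)[C@H]1C[C@H](OC(=O)CCCCCCCCCCCCC)[C@H](CCCCC)O1 | target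

## Step count and risks

Total step count: 11. Longest linear sequence: 10 steps (steps 1 to 9 and 11).

Steps most likely to fail:

1. Step 4. The ligand on chromium may not control the face of an unbranched aldehyde well enough, which would give the C2 epimer and hence the 2,5-cis ring, and ring closure may lag in the coupling medium. The fallback sets out from 5 and 6 and sets C2 by reduction instead of by the carbon–carbon bond formation. A ligand-free coupling (CrCl2 in excess, NiCl2 cat., DMF) would give the carbinol epimer mixture (2S,5RS)-1-(benzyloxy)-5-hydroxy-4-methylidenedecan-2-yl methanesulfonate F1. Dess–Martin oxidation would give the enone (2S)-1-(benzyloxy)-4-methylidene-5-oxodecan-2-yl methanesulfonate F2. Corey–Bakshi–Shibata reduction (catecholborane, the oxazaborolidine antipode that gives the (5S) alcohol, toluene, −78 °C) would give 7 as one epimer, which is isolated. Ring closure with KN(SiMe3)2 in THF at −20 °C returns to the route at 8.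

2. Step 11. Chelation may be incomplete, so that the two faces of the aldehyde are poorly distinguished; the α-alkoxy aldehyde may epimerise at C5; and part of the reagent may attack the ester. The fallback sets out from 15 and sets C1′ by ketone reduction instead of by the addition. Addition of 17 without additive would give the carbinol epimer mixture (2S,3S,5R)-5-[(1RS)-1-hydroxydec-9-en-1-yl]-2-pentyloxolan-3-yl tetradecanoate F3. Dess–Martin oxidation would give the ketone (2S,3S,5R)-5-(dec-9-enoyl)-2-pentyloxolan-3-yl tetradecanoate F4. Reduction with LiBH(s-Bu)3 in THF at −78 °C under non-chelation (Felkin–Anh) control should give the threo alcohol and returns to the route at 18.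

3. Step 6. The C5 substituent sits on the ring face that the hydride should use, so facial selectivity may drop, and the ketone may epimerise at C2 on handling. The fallback sets out from 10 and makes use of the wrong epimer by inversion. Reduction with NaBH4 in MeOH at −40 °C and separation would give 11 together with the trans alcohol (2S,3R,5R)-5-[(benzyloxy)methyl]-2-pentyloxolan-3-ol F5. Mitsunobu esterification of F5 (tetradecanoic acid, PPh3, diisopropyl azodicarboxylate, THF) inverts C3 and returns to the route at 13, while 11 is acylated as in step 7.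

Further compounds
F1 | step 4 | (2S,5RS)-1-(benzyloxy)-5-hydroxy-4-methylidenedecan-2-yl methanesulfonate | c1ccccc1COC[C@@H](OS(C)(=O)=O)CC(=C)C(O)CCCCC
F2 | step 4 | (2S)-1-(benzyloxy)-4-methylidene-5-oxodecan-2-yl methanesulfonate | c1ccccc1COC[C@@H](OS(C)(=O)=O)CC(=C)C(=O)CCCCC
F3 | step 11 | (2S,3S,5R)-5-[(1RS)-1-hydroxydec-9-en-1-yl]-2-pentyloxolan-3-yl tetradecanoate | C=CCCCCCCCC(O)[C@H]1C[C@H](OC(=O)CCCCCCCCCCCCC)[C@H](CCCCC)O1
F4 | step 11 | (2S,3S,5R)-5-(dec-9-enoyl)-2-pentyloxolan-3-yl tetradecanoate | C=CCCCCCCCC(=O)[C@H]1C[C@H](OC(=O)CCCCCCCCCCCCC)[C@H](CCCCC)O1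
F5 | step 6 | (2S,3R,5R)-5-[(benzyloxy)methyl]-2-pentyloxolan-3-ol | c1ccccc1COC[C@H]1C[C@@H](O)[C@H](CCCCC)O1
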